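**Plan**
- Retrosynthetic cuts, in order: the O7–CH2 ether bond to the (E)-4-hydroxy-3-methylbut-2-enyl chain; the C3–OH and C4=O oxygens, taken back to a C3=C4 alkene; the C3–C4 bond of ring C; the O1–C2 bond.
- Enabling feature: C3 and C4 of ring C are adjacent and both oxygenated, so they can be carried as one alkene. That alkene is closed by metathesis between a vinyl group on C4a of ring A and the vinyl group of an aryl allyl ether whose carbinol carbon is C2.
- Forward: rings A and B are bought as arenes and joined through O1–C2; ring C closes by metathesis; dihydroxylation, C4 oxidation and debenzylation give aromadendrin; the chain is attached last at O7 and unmasked.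
- Stereochemistry: C2 by catalyst control in an iridium–phosphoramidite allylic etherification; C3 by substrate control (osmylation anti to the C2 aryl group); the E alkene of the chain by SeO2 allylic oxidation.

Key step: step 7

Assumption: the (Sa,S,S) enantiomer of the phosphoramidite L (binaphthyl-2,2'-diyl N,N-bis(1-phenylethyl)phosphoramidite) is taken to give the S ether in step 6. If a model run shows the opposite sense, the (Ra,R,R) ligand is used with nothing else changed.

Remark: C2 is S in 9 and 10 and R from 11 onward, and C3 is S in 11 and R from 12 onward. Both changes come only from CIP priorities; the spatial arrangement is the same throughout.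

**Route**

Step 1
Reactants: 1 2,4,6-trihydroxybenzaldehyde
Product: 2 4,6-bis(benzyloxy)-2-hydroxybenzaldehyde
Conditions: BnBr (2.05 equiv), K2CO3 (2.2 equiv), DMF, 0 °C → rt
Reagents that add atoms: benzyl bromide, BrCc1ccccc1
Why: Williamson etherification alkylates the 4-OH and one ortho OH, while the remaining ortho OH is hydrogen-bonded to the formyl oxygen, is the least nucleophilic and should stay free with two equivalents of halide.

Step 2
Reactants: 2 4,6-bis(benzyloxy)-2-hydroxybenzaldehyde
Product: 3 3,5-bis(benzyloxy)-2-vinylphenol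
Conditions: Ph3PCH3Br (1.5 equiv), KOt-Bu (2.5 equiv), THF, 0 °C → rt; neutral work-up, used promptly
Reagents that add atoms: methyltriphenylphosphonium bromide, [Br-].C[P+](c1ccccc1)(c1ccccc1)c1ccccc1
Why: Wittig methylenation of a salicylaldehyde, in which one equivalent of base is spent on the phenol and methylenetriphenylphosphorane converts the formyl group of the phenoxide into the vinyl group.

Step 3
Reactants: 4 4-(benzyloxy)benzaldehyde
Product: 5 ethyl (E)-3-[4-(benzyloxy)phenyl]prop-2-enoate
Conditions: (EtO)2P(O)CH2CO2Et, NaH, THF, 0 °C → rt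
Reagents that add atoms: triethyl phosphonoacetate, CCOC(=O)CP(=O)(OCC)OCC
Why: Horner–Wadsworth–Emmons olefination of an aromatic aldehyde with a stabilised phosphonate anion should give the E cinnamate.

Step 4
Reactants: 5 ethyl (E)-3-[4-(benzyloxy)phenyl]prop-2-enoate
Product: 6 (E)-3-[4-(benzyloxy)phenyl]prop-2-en-1-ol
Conditions: i-Bu2AlH (2.2 equiv), CH2Cl2, −78 °C
Reagents that add atoms: none
Why: 1,2-reduction of an α,β-unsaturated ester by i-Bu2AlH at low temperature gives the allylic alcohol and leaves the alkene and the benzyl ether untouched.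

Step 5
Reactants: 6 (E)-3-[4-(benzyloxy)phenyl]prop-2-en-1-ol
Product: 7 (E)-3-[4-(benzyloxy)phenyl]allyl methyl carbonate
Conditions: ClCO2Me, pyridine, CH2Cl2, 0 °C
Reagents that add atoms: methyl chloroformate, COC(=O)Cl
Why: O-acylation of the primary allylic alcohol with a chloroformate installs the carbonate leaving group needed for the allylic substitution.

Step 6
Reactants: 3 3,5-bis(benzyloxy)-2-vinylphenol; 7 (E)-3-[4-(benzyloxy)phenyl]allyl methyl carbonate
Product: 9 (S)-1-[4-(benzyloxy)phenyl]allyl 3,5-bis(benzyloxy)-2-vinylphenyl ether, via lithium 3,5-bis(benzyloxy)-2-vinylphenoxide 8 (not isolated)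
Conditions: n-BuLi (1.0 equiv), THF, −78 → 0 °C; then 7 (1.1 equiv), [Ir(cod)Cl]2 (2 mol %), (Sa,S,S)-L (4 mol %, preactivated with n-PrNH2), THF, rt; Et3N-deactivated silica
Reagents that add atoms: none
Why: Iridium-catalysed asymmetric allylic etherification, in which the carbonate adds oxidatively to the cyclometalated monovalent iridium phosphoramidite complex and the lithium aryloxide attacks the aryl-substituted terminus of the trivalent iridium allyl intermediate, so the branched ether forms and the ligand fixes the face of attack that makes C2 S.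

Step 7
Reactants: 9 (S)-1-[4-(benzyloxy)phenyl]allyl 3,5-bis(benzyloxy)-2-vinylphenyl ether
Product: 10 (2S)-5,7-bis(benzyloxy)-2-[4-(benzyloxy)phenyl]-2H-chromene
Conditions: second-generation Grubbs catalyst RuCl2(=CHPh)(PCy3)(H2IMes) (5 mol %), CH2Cl2 (5 mM), 20 °C, Ar, dark; used directly in step 8
Reagents that add atoms: none
Why: This is a ring-closing olefin metathesis of a 2-vinylphenyl allyl ether to a 2H-chromene, a known reaction type: the ruthenium benzylidene first exchanges with the less hindered vinyl group of the allylic ether, the new alkylidene adds across the styrenyl C=C on C4a in a [2+2] cycloaddition to a ruthenacyclobutane, and cycloreversion releases the C3=C4 bond and a ruthenium methylidene. Ring C (O1, C2, C3, C4, C4a, C8a) closes as a six-membered ring by this intramolecular metathesis of two terminal vinyl groups held together by the O1–C8a–C4a tether, and the ring imposes the cis geometry of the new alkene. No stereocentre is created; the only stereochemical demand is that C2 stays S, which should hold because C2 is a non-enolisable ether carbon that takes no part in bond making and because the mild temperature and exclusion of light suppress electrocyclic opening of the chromene to the achiral ortho-quinone methide. The two vinyl groups are the only metathesis-active alkenes, high dilution disfavours cross-metathesis dimers, and loss of ethene makes the closure irreversible.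

Step 8
Reactants: 10 (2S)-5,7-bis(benzyloxy)-2-[4-(benzyloxy)phenyl]-2H-chromene
Product: 11 (2R,3S,4S)-5,7-bis(benzyloxy)-2-[4-(benzyloxy)phenyl]chromane-3,4-diol
Conditions: OsO4 (2 mol %), NMO (1.5 equiv), acetone/H2O 9:1, 0 °C → rt, dark
Reagents that add atoms: osmium tetroxide, O=[Os](=O)(=O)=O (delivers both oxygen atoms); N-methylmorpholine N-oxide, C[N+]1([O-])CCOCC1, and water, O (replenish the oxygen of the catalyst)
Why: Upjohn dihydroxylation, in which OsO4 adds suprafacially to the electron-rich cis C3=C4 bond from the face opposite the C2 aryl group, so the two hydroxyls are cis to each other and the 3-OH is trans to the aryl group.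

Step 9
Reactants: 11 (2R,3S,4S)-5,7-bis(benzyloxy)-2-[4-(benzyloxy)phenyl]chromane-3,4-diol
Product: 12 (2R,3R)-5,7-bis(benzyloxy)-2-[4-(benzyloxy)phenyl]-3-hydroxychroman-4-one
Conditions: DDQ (1.2 equiv), 1,4-dioxane, rt, dark
Reagents that add atoms: none
Why: DDQ oxidation of an electron-rich benzylic alcohol, in which hydride is abstracted only from C4–H because the resulting cation is stabilised by the 5,7-dialkoxy ring A and O1, so the C4 carbinol becomes the ketone and the non-benzylic C3 carbinol keeps its configuration.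

Step 10
Reactants: 12 (2R,3R)-5,7-bis(benzyloxy)-2-[4-(benzyloxy)phenyl]-3-hydroxychroman-4-one
Product: 13 (2R,3R)-3,5,7-trihydroxy-2-(4-hydroxyphenyl)chroman-4-one (aromadendrin)
Conditions: H2 (1 atm), 10% Pd/C, EtOAc/MeOH 1:1, rt
Reagents that add atoms: none
Why: Catalytic hydrogenolysis cleaves the three aryl benzyl ethers under conditions that should leave the chelated aryl ketone and the ring C–O bonds of a dihydroflavonol intact.

Step 11
Reactants: 14 prenyl acetate (3-methylbut-2-en-1-yl acetate)
Product: 15 (2E)-4-hydroxy-3-methylbut-2-en-1-yl acetate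
Conditions: SeO2 (0.3 equiv), t-BuOOH (70% aq., 2.5 equiv), salicylic acid (cat.), CH2Cl2, rt
Reagents that add atoms: selenium dioxide, O=[Se]=O (oxygen-transfer agent); tert-butyl hydroperoxide, CC(C)(C)OO (terminal oxygen source)
Why: SeO2/t-BuOOH allylic oxidation (ene reaction, then [2,3]-sigmatropic shift) hydroxylates the methyl group trans to the CH2OAc chain of the trisubstituted alkene, which gives the E allylic alcohol.

Step 12
Reactants: 15 (2E)-4-hydroxy-3-methylbut-2-en-1-yl acetate
Product: 16 (2E)-4-[(tert-butyldimethylsilyl)oxy]-3-methylbut-2-en-1-yl acetate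
Conditions: TBSCl, imidazole, DMF, 0 °C → rt
Reagents that add atoms: tert-butyldimethylsilyl chloride, CC(C)(C)[Si](C)(C)Cl
Why: Silylation of the primary allylic alcohol under imidazole catalysis masks the hydroxyl that has to reach the target.

Step 13
Reactants: 16 (2E)-4-[(tert-butyldimethylsilyl)oxy]-3-methylbut-2-en-1-yl acetate
Product: 17 (2E)-4-[(tert-butyldimethylsilyl)oxy]-3-methylbut-2-en-1-ol
Conditions: K2CO3 (cat.), MeOH, 0 °C → rt
Reagents that add atoms: none
Why: Base-catalysed transesterification removes the acetate and leaves the silyl ether and the alkene geometry intact.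

Step 14
Reactants: 17 (2E)-4-[(tert-butyldimethylsilyl)oxy]-3-methylbut-2-en-1-ol
Product: 18 {[(2E)-4-bromo-2-methylbut-2-en-1-yl]oxy}(tert-butyl)dimethylsilane
Conditions: CBr4, PPh3, 2,6-lutidine, CH2Cl2, 0 °C
Reagents that add atoms: carbon tetrabromide, BrC(Br)(Br)Br
Why: Appel bromination displaces the oxyphosphonium of the primary allylic alcohol by SN2 attack of bromide, which at 0 °C should cause neither allylic transposition nor loss of the E geometry.

Step 15
Reactants: 13 (2R,3R)-3,5,7-trihydroxy-2-(4-hydroxyphenyl)chroman-4-one; 18 {[(2E)-4-bromo-2-methylbut-2-en-1-yl]oxy}(tert-butyl)dimethylsilane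
Product: 19 (2R,3R)-7-{[(2E)-4-[(tert-butyldimethylsilyl)oxy]-3-methylbut-2-en-1-yl]oxy}-3,5-dihydroxy-2-(4-hydroxyphenyl)chroman-4-one
Conditions: 18 (1.1 equiv), K2CO3 (1.1 equiv), degassed acetone, Ar, 40 °C
Reagents that add atoms: none
Why: Williamson etherification under weak base, in which only the 7-OH (para to the carbonyl and the most acidic hydroxyl) is deprotonated by one equivalent of K2CO3, the 5-OH being chelated, the 4'-OH less acidic and the 3-OH an alcohol, and the 7-phenoxide displaces the allylic bromide by SN2.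

Step 16
Reactants: 19 (2R,3R)-7-{[(2E)-4-[(tert-butyldimethylsilyl)oxy]-3-methylbut-2-en-1-yl]oxy}-3,5-dihydroxy-2-(4-hydroxyphenyl)chroman-4-one
Product: 20 (2R,3R)-3,5-dihydroxy-7-{[(2E)-4-hydroxy-3-methylbut-2-en-1-yl]oxy}-2-(4-hydroxyphenyl)chroman-4-one (EANPDB:RUTA_00030)
Conditions: HF·pyridine, THF/pyridine, 0 °C → rt
Reagents that add atoms: none
Why: Fluoride-mediated desilylation under mildly acidic, buffered conditions cleaves the Si–O bond and should spare the base-sensitive dihydroflavonol, the allyl aryl ether and both stereocentres.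

**Compound list**

1 | 2,4,6-trihydroxybenzaldehyde | O=Cc1c(O)cc(O)cc1O | starting material
2 | 4,6-bis(benzyloxy)-2-hydroxybenzaldehyde | O=Cc1c(O)cc(OCc2ccccc2)cc1OCc1ccccc1 | intermediate
3 | 3,5-bis(benzyloxy)-2-vinylphenol | C=Cc1c(O)cc(OCc2ccccc2)cc1OCc1ccccc1 | intermediate
4 | 4-(benzyloxy)benzaldehyde | O=Cc1ccc(OCc2ccccc2)cc1 | starting material
5 | ethyl (E)-3-[4-(benzyloxy)phenyl]prop-2-enoate | CCOC(=O)/C=C/c1ccc(OCc2ccccc2)cc1 | intermediate
6 | (E)-3-[4-(benzyloxy)phenyl]prop-2-en-1-ol | OC/C=C/c1ccc(OCc2ccccc2)cc1 | intermediate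
7 | (E)-3-[4-(benzyloxy)phenyl]allyl methyl carbonate | COC(=O)OC/C=C/c1ccc(OCc2ccccc2)cc1 | intermediate
8 | lithium 3,5-bis(benzyloxy)-2-vinylphenoxide | [Li+].[O-]c1cc(OCc2ccccc2)cc(OCc2ccccc2)c1C=C | intermediate
9 | (S)-1-[4-(benzyloxy)phenyl]allyl 3,5-bis(benzyloxy)-2-vinylphenyl ether | C=Cc1c(OCc2ccccc2)cc(OCc2ccccc2)cc1O[C@H](c1ccc(OCc2ccccc2)cc1)C=C | intermediate
10 | (2S)-5,7-bis(benzyloxy)-2-[4-(benzyloxy)phenyl]-2H-chromene | C(c1ccccc1)Oc1cc(OCc2ccccc2)c2c(c1)O[C@H](c1ccc(OCc3ccccc3)cc1)C=C2 | intermediate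
11 | (2R,3S,4S)-5,7-bis(benzyloxy)-2-[4-(benzyloxy)phenyl]chromane-3,4-diol | C(c1ccccc1)Oc1cc(OCc2ccccc2)c2c(c1)O[C@H](c1ccc(OCc3ccccc3)cc1)[C@@H](O)[C@H]2O | intermediate
12 | (2R,3R)-5,7-bis(benzyloxy)-2-[4-(benzyloxy)phenyl]-3-hydroxychroman-4-one | C(c1ccccc1)Oc1cc(OCc2ccccc2)c2c(c1)O[C@H](c1ccc(OCc3ccccc3)cc1)[C@@H](O)C2=O | intermediate
13 | (2R,3R)-3,5,7-trihydroxy-2-(4-hydroxyphenyl)chroman-4-one (aromadendrin) | Oc1cc(O)c2c(c1)O[C@H](c1ccc(O)cc1)[C@@H](O)C2=O | intermediate
14 | prenyl acetate | CC(C)=CCOC(C)=O | starting material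
15 | (2E)-4-hydroxy-3-methylbut-2-en-1-yl acetate | C/C(=C\COC(C)=O)CO | intermediate
16 | (2E)-4-[(tert-butyldimethylsilyl)oxy]-3-methylbut-2-en-1-yl acetate | C/C(=C\COC(C)=O)CO[Si](C)(C)C(C)(C)C | intermediate
17 | (2E)-4-[(tert-butyldimethylsilyl)oxy]-3-methylbut-2-en-1-ol | C/C(=C\CO)CO[Si](C)(C)C(C)(C)C | intermediate
18 | {[(2E)-4-bromo-2-methylbut-2-en-1-yl]oxy}(tert-butyl)dimethylsilane | C/C(=C\CBr)CO[Si](C)(C)C(C)(C)C | intermediate
19 | (2R,3R)-7-{[(2E)-4-[(tert-butyldimethylsilyl)oxy]-3-methylbut-2-en-1-yl]oxy}-3,5-dihydroxy-2-(4-hydroxyphenyl)chroman-4-one | C/C(=C\COc1cc(O)c2c(c1)O[C@H](c1ccc(O)cc1)[C@@H](O)C2=O)CO[Si](C)(C)C(C)(C)C | intermediate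
20 | (2R,3R)-3,5-dihydroxy-7-{[(2E)-4-hydroxy-3-methylbut-2-en-1-yl]oxy}-2-(4-hydroxyphenyl)chroman-4-one | C/C(=C\COc1cc(O)c2c(c1)O[C@H](c1ccc(O)cc1)[C@@H](O)C2=O)CO | target

**Count**

Total steps: 16. Longest linear sequence: 10 steps (4 → 5 → 6 → 7 → 9 → 10 → 11 → 12 → 13 → 19 → 20; steps 3–10, 15, 16).

**Steps most likely to fail**

Step 6. The electron-rich 1-arylallyl aryl ether may ionise reversibly on the iridium catalyst or on acidic surfaces, which would erode the enantiomeric purity and the branched-to-linear ratio. Fallback, from 4 and 3 back to 9: addition of CH2=CHMgBr to aldehyde 4 (THF, 0 °C) would give racemic 1-[4-(benzyloxy)phenyl]prop-2-en-1-ol F1. Kinetic resolution with immobilised Candida antarctica lipase B and vinyl acetate should acetylate the R enantiomer to (R)-1-[4-(benzyloxy)phenyl]allyl acetate F2, which is separated from the unreacted S alcohol. Methanolysis (K2CO3, MeOH, 0 °C) would give (R)-1-[4-(benzyloxy)phenyl]prop-2-en-1-ol F3. Mitsunobu etherification of phenol 3 with F3 (PPh3, DIAD, toluene, −20 °C) should then give 9 with inversion at the carbinol carbon.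

Step 9. Hydride abstraction may be slow because the C4–H bond of the cis diol lies near the plane of ring A, and competing ionisation of the C4 hydroxyl or attack at C2–H would lead to over-oxidation and decomposition. Fallback, from 11 back to 12: the less hindered equatorial C3 hydroxyl is silylated selectively (Et3SiCl, imidazole, CH2Cl2, −40 °C) to (2R,3S,4S)-5,7-bis(benzyloxy)-2-[4-(benzyloxy)phenyl]-3-(triethylsilyloxy)chroman-4-ol F4. The remaining C4 carbinol is oxidised with Dess–Martin periodinane (NaHCO3, CH2Cl2) to (2R,3R)-5,7-bis(benzyloxy)-2-[4-(benzyloxy)phenyl]-3-(triethylsilyloxy)chroman-4-one F5. HF·pyridine in THF at 0 °C removes the silyl group and gives 12.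

Step 15. Alkylation may also occur at the ring B phenol, and base may cause ring opening with epimerisation at C2 or aerial dehydrogenation to the flavonol. Fallback, from 13 and 17 back to 19: peracetylation (Ac2O, pyridine, DMAP cat.) would give (2R,3R)-aromadendrin 3,5,7,4'-tetraacetate F6. Selective removal of the most labile 7-O-acetyl group (PhSH, imidazole, NMP, 0 °C) would give (2R,3R)-aromadendrin 3,5,4'-triacetate F7. Mitsunobu etherification of its free 7-OH with alcohol 17 (PPh3, DIAD, THF, 0 °C) under neutral conditions would give (2R,3R)-7-{[(2E)-4-[(tert-butyldimethylsilyl)oxy]-3-methylbut-2-en-1-yl]oxy}aromadendrin 3,5,4'-triacetate F8. Ammonolysis of the three acetates (NH3, MeOH, 0 °C, Ar) returns to 19.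

**Further compounds**

F1 | step 6 | rac-1-[4-(benzyloxy)phenyl]prop-2-en-1-ol | OC(c1ccc(OCc2ccccc2)cc1)C=C
F2 | step 6 | (R)-1-[4-(benzyloxy)phenyl]allyl acetate | CC(=O)O[C@@H](c1ccc(OCc2ccccc2)cc1)C=C
F3 | step 6 | (R)-1-[4-(benzyloxy)phenyl]prop-2-en-1-ol | O[C@@H](c1ccc(OCc2ccccc2)cc1)C=C
F4 | step 9 | (2R,3S,4S)-5,7-bis(benzyloxy)-2-[4-(benzyloxy)phenyl]-3-(triethylsilyloxy)chroman-4-ol | C(c1ccccc1)Oc1cc(OCc2ccccc2)c2c(c1)O[C@H](c1ccc(OCc3ccccc3)cc1)[C@@H](O[Si](CC)(CC)CC)[C@H]2O
F5 | step 9 | (2R,3R)-5,7-bis(benzyloxy)-2-[4-(benzyloxy)phenyl]-3-(triethylsilyloxy)chroman-4-one | C(c1ccccc1)Oc1cc(OCc2ccccc2)c2c(c1)O[C@H](c1ccc(OCc3ccccc3)cc1)[C@@H](O[Si](CC)(CC)CC)C2=O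
F6 | step 15 | (2R,3R)-aromadendrin 3,5,7,4'-tetraacetate | CC(=O)Oc1cc(OC(C)=O)c2c(c1)O[C@H](c1ccc(OC(C)=O)cc1)[C@@H](OC(C)=O)C2=O
F7 | step 15 | (2R,3R)-aromadendrin 3,5,4'-triacetate (7-OH free) | Oc1cc(OC(C)=O)c2c(c1)O[C@H](c1ccc(OC(C)=O)cc1)[C@@H](OC(C)=O)C2=O
F8 | step 15 | (2R,3R)-7-{[(2E)-4-[(tert-butyldimethylsilyl)oxy]-3-methylbut-2-en-1-yl]oxy}aromadendrin 3,5,4'-triacetate | C/C(=C\COc1cc(OC(C)=O)c2c(c1)O[C@H](c1ccc(OC(C)=O)cc1)[C@@H](OC(C)=O)C2=O)CO[Si](C)(C)C(C)(C)C
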